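13.6 left-handed product for each spent catalyst A at 50 °C: this was my turnover per kill, and I carried it through four flasks of a racemate, whose partner both decomposes and destroys the catalyst.

    partner → decomposed reagent (k1 = 0.90 s⁻¹, Ea1 = 78.0 kJ mol⁻¹)
    2 free catalyst → spent catalyst B (k2 = 30000 M⁻¹ s⁻¹, Ea2 = 40.0 kJ mol⁻¹)
    partner + free catalyst → spent catalyst A (k3 = 1100 M⁻¹ s⁻¹, Ea3 = 45.0 kJ mol⁻¹)
    partner + free catalyst + left-handed substrate → free catalyst + left-handed product (k4 = 1.5 × 10⁷ M⁻² s⁻¹, Ea4 = 13.0 kJ mol⁻¹)
    partner + free catalyst + right-handed substrate → free catalyst + right-handed product (k5 = 7.3 × 10⁶ M⁻² s⁻¹, Ea5 = 13.0 kJ mol⁻¹)
    (constants at 50 °C)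

| flask | left-handed substrate | partner | free catalyst | right-handed substrate | time | remark | temperature |
|---|---|---|---|---|---|---|---|
| ash | 1.0 mM | 1.00 equiv | 0.96 mol% | 1.0 mM | 1.0 min | at 50 °C until 12 s, from then on at −10 °C |  |
| oak | 1.0 mM | 1.00 equiv | 0.96 mol% | 1.0 mM | 1.0 min |  | −10 °C |
| birch | 1.0 mM | 1.00 equiv | 0.96 mol% | 1.0 mM | 1.0 min |  | 50 °C |
| larch | 1.0 mM | 1.00 equiv | 0.96 mol% | 1.0 mM | 1.0 min |  | 20 °C |

- free catalyst is single-handed; left-handed substrate and right-handed substrate are mirror images of each other, charged as a racemate, each of them at the stated concentration
- a step written with two of one species runs at k times the square of its concentration and takes two of it each time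
- constants are those at 50 °C; use the activation energies for any other temperature

- the flask that comes out highest in amount of left-handed product, in percent of the left-handed substrate and right-handed substrate together charged, or "all alike" when all lie within 1.5 percentage points (ash / oak / birch / larch / all alike)
- left-handed product at the end, in percent of the left-handed substrate and right-handed substrate together charged, ash
- left-handed product at the end, in percent of the left-handed substrate and right-handed substrate together charged, oak
- left-handed product at the end, in percent of the left-handed substrate and right-handed substrate together charged, birch
- left-handed product at the end, in percent of the left-handed substrate and right-handed substrate together charged, larch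

The step to left-handed product and the step to spent catalyst A both run on partner times free catalyst. Those two cancel in the ratio of their rates, so with the left-handed substrate frozen at its full charge, that ratio is the turnover per kill at every moment. It rose on cooling, to 46.1 at 20 °C for larch and 206 at −10 °C for oak.

Decomposition alone gives the partner a mean life of about 1.11 s at 50 °C, far shorter than the 12 s hot stage of ash, so I treated ash as birch. I guessed that a fraction 0.5 of the catalyst would end as spent catalyst A. That gave 3.27% for ash, 3.27% for birch and 11.1% for larch.

For oak the same guess gave 49.5%, but a fraction 0.673 of the turnover goes left at the start, and at that split the partner's charge pays for 33.6% of left-handed product. With the free catalyst frozen at 0.5 of its charge and both substrates at their full charge, the two product steps consume partner pseudo-first-order at 0.0355 s⁻¹, so my estimate put oak below 29.6%. My pick was oak.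

The forecast also chose oak, with ash 7.7%, oak 42%, birch 7.7% and larch 24%. It states “I took equivalents and mol% on the two substrates together”, whereas I took them on the left-handed substrate.

The flasks gave oak as highest: ash 3.38%, oak 24.7%, birch 3.38%, larch 12.8%.

In birch, spent catalyst A stood at the end at 53.4% of the catalyst charged, and the turnover per kill turns that into 3.50% of left-handed product. The neighbour of ash was charged with 3.8 mol% of free catalyst, and 33.7% of it stood as spent catalyst A at the end, against 53.4% in ash. With its left-handed substrate taken midway between full charge and the 84% remaining, the same ratio gave 8.01%. That neighbour flask ended at 8.02%.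

The rate constants come from no measurement, and the outcome is calculated.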